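**Remarks.** Ring atoms are numbered as in a chroman (O1, C2, C3, C4, C4a, C5–C8, C8a); the aryl group on C2 is ring B and the chain on C4 is numbered C1'' to C4'' outward from the ring. The CIP label of C4 switches between R and S along the route only because the priorities of its neighbours change; the spatial arrangement set in step 11 is never altered. Allyltributylstannane, the amide phosphonate of step 3 and vinylmagnesium bromide are assumed to be purchased reagents.

## Analysis of the target

Target 33 is a flavan. Ring A carries a free hydroxyl on C5, a methoxy group on C7 and an (E)-4-hydroxycinnamoyl ketone on C8; C2 bears a 4-hydroxyphenyl group (ring B) and C4 a 2-hydroxy-4-(4-hydroxyphenyl)butyl chain. There are three stereocentres. C2 (R) and C4 (S) are 1,3-related on the pyran ring with the aryl group and the chain on opposite faces (2,4-trans). The carbinol C2'' (R) lies one methylene away from C4 in a freely rotating chain, so the ring cannot be relied on to set it. The sensitive parts are the chalcone enone (hydride, hydrogenation, conjugate addition), the benzylic C2–O1 bond (it ionises under acid because ring B is para-oxygenated), four phenols and an electron-rich ring A. The difficulties are the trans relationship across the pyran ring, the remote carbinol, and the regiochemistry of ring A: O5 and O7 are differentiated, and C8 rather than C6 carries the acyl group. The strategy rests on the fact that O1–C8a and C4–C4a are bonds from two neighbouring carbons of ring A, exactly the two bonds an aryne C4a≡C8a forms when it takes up an oxygen nucleophile and then a carbon electrophile. The C5 oxygen sits next to C4a, and an alkoxy group in that position sends the nucleophile to the far aryne carbon (C8a) and leaves the carbanion on C4a, which is what the ring closure requires.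

## Retrosynthetic reasoning

**Protecting groups (33 from 32).** The three aryl phenols outside ring A are carried as MOM ethers, which tolerate fluoride, organolithium reagents, hydride and hydrogenation. The C5 phenol and the C2'' alcohol are carried as tert-butyldimethylsilyl ethers in the late stages. All five groups are acid-labile, so one mild acidic operation releases 33 and no step follows that could damage the chalcone.

**C8–C(=O) bond (32 from 29 and 5).** The cinnamoyl group is added last because its enone would not survive the reduction and hydrogenation needed for the chain. The bond is cut at the ring so that the whole enone arrives as the N-methoxy-N-methylamide 5, already needed for the other fragment. C8 becomes nucleophilic by halogen–lithium exchange of bromide 29. Direct deprotonation at C8 was not chosen, because the aryl MOM ethers are strong directing groups and would compete. The bromide comes from 28, where the bulky silyloxy group on C5 shields C6 and leaves C8 as the accessible position.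

**Chain adjustment (28 from 27, 26 and 24).** The saturated carbinol chain is traced to the enone of 24. Reducing the ketone while the alkene is still present gives the reagent two clearly different flanks (styryl against CH2), which a saturated ketone would not offer. One hydrogenation then saturates the alkene and removes the C5 benzyl group (26 to 27), and silylation gives 28.

**Key disconnection (24 from 8 and 19).** O1–C8a and C4–C4a are cut together. This gives aryne 21, released from silyl triflate 19, and the open-chain hydroxy dienone 8, whose alkoxide supplies O1 and whose nearer enone β-carbon becomes C4. One operation builds the pyran ring and C4. C2 is set beforehand and is untouched because its C–O bond is not broken. The forward step must add the alkoxide to the aryne carbon remote from the benzyloxy group and close the carbanion on the enone before it is protonated. The alternative of cutting O1–C2 would require a benzylic cation or displacement at C2 and would put its configuration at risk.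

**Hydroxy dienone (8 from 4 and 7; both from 2; 2 from 1).** The C4=Cα alkene of 8 is cut by cross-metathesis into homoallylic alcohol 4 and vinyl ketone 7. Alcohol 4 comes from aldehyde 2 by asymmetric allylation, which sets C2. Dienone 7 comes from amide 5 and a vinyl Grignard reagent, and 5 from the same aldehyde 2 by olefination. A single aldehyde therefore supplies ring B, the chain aryl group and, through 5, the chalcone aryl group.

**Aryne precursor (19 from 17, 13, 12, 10 and 9).** The triflate oxygen of 19 sits where the aldehyde carbon of 9 was. Benzylation (10), oxidative replacement of the formyl group by hydroxyl (12), carbamoylation (13), carbamate-directed silylation at the only free ortho position (17) and carbamate-to-triflate exchange give 19. Because the phenol of 12 has one free ortho position, only one aryne can form, with the benzyloxy group next to the carbon that will become C4a.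

## Alternatives that were turned down

**Alternative 1:** The chain oxygen on C2'' is first tied to C2 in a tetrahydropyran, and the cuts are C2–C3 and C4–C4a. A silyl triflate Lewis acid ionises acetoxy ether A2 (epimeric at the acetal carbon), the oxocarbenium ion closes onto the terminal alkene (Prins), and the secondary ring cation is intercepted by phloroglucinol A3 (Friedel–Crafts) to give the all-cis tetrahydropyran A1. The benzylic C2–O bond must later be transferred from the chain oxygen to a ring A phenol to give the chroman.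
- **For:** One chair-like cascade fixes the C4/C2'' relationship from a single carbinol centre. This is stronger than the chosen route, which needs a separate reagent-controlled reduction for C2''. The symmetric arene A3 needs no regiocontrol in the C–C bond formation.
- **Against:** The ether transposition passes through a benzylic cation at C2, so C2 is set only by whatever preference the re-closure has, and 2,4-trans is not assured. The cation can also lose a proton or alkylate ring A at carbon. The three equivalent hydroxyls of A1 must afterwards be told apart (one as O1, one free, one methylated), and the C6/C8 question remains. The free triol may be alkylated more than once in the key step.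
- **Comparison:** The chosen route installs each ring A oxygen in its final form from the start and never breaks the C2–O bond, at the cost of one extra step for C2''.

**Alternative 2:** The only cut is O1–C2. The open 1,3-diarylpropane A5, which already holds C4, C2'' and the C8 acetyl group, is oxidised by a quinone hydride acceptor at the CH2 next to the para-benzyloxyphenyl ring, and the neighbouring phenol adds to the cation to give flavan A4.
- **For:** The C8 acyl carbon is present from the outset, so the chalcone follows by aldol condensation and no C6/C8 selection is needed. On this point it is stronger than the chosen route.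
- **Against:** C2 is created from a planar cation under 1,3-induction from C4 alone, so the trans outcome is as uncertain as in the chosen key step but now concerns the centre that is otherwise easiest to set by a reagent. The oxidant must discriminate between several activated C–H bonds (C4–H on the very electron-rich ring A, the second arylethyl CH2, and the C2–H of the product, which is more oxidisable than the starting CH2). The acetyl-chelated phenol is a weak nucleophile. A5 is a long linear target with a benzylic stereocentre on a hexasubstituted arene and four different oxygen protecting groups.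
- **Comparison:** The chosen route pays with a late C8 functionalisation but sets C2 by a reliable allylation and forms the ring convergently from two short fragments.

**Alternative 3:** The cuts are C3–C4 and O1–C2. A chiral phosphoric acid dehydrates the ortho-hydroxybenzylic alcohol A7 to the ortho-quinone methide A9, which takes up 4-(tert-butyldimethylsilyloxy)styrene A8 in a hetero-[4+2] addition to give chroman A6.
- **For:** This is the most convergent plan. A6 already carries the complete chain with C2'' and a free C5 hydroxyl, so fewer steps follow the key step than in the chosen route. The two ortho hydroxyls of A7 are equivalent, so no regiochemical issue arises in forming A9.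
- **Against:** A9 has hydrogens on the carbon next to the methide and is expected to tautomerise to a 2-alkenylphenol faster than it is trapped by a modest dienophile. These cycloadditions normally place the C2 aryl and C4 substituent cis (endo), whereas the target is trans. The catalyst would have to override that preference and control two new centres in the presence of the resident C2'' centre. The aryl silyl ethers are exposed to acid, and the C8 acylation problem remains.
- **Comparison:** The chosen route is longer after the key step, but each stereocentre has its own control element: C2 by allylation, C4 by the geometry of an intramolecular closure, C2'' by a reduction catalyst.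

Key step: step 11

## Route

**Step 1**
Reactants: 1 4-hydroxybenzaldehyde
Product: 2 4-(methoxymethoxy)benzaldehyde
Conditions: MOMCl, i-Pr2NEt, CH2Cl2, 0 °C → rt
Reagents that add atoms: chloromethyl methyl ether, COCCl
Why: O-alkylation of the phenoxide by the chloromethyl ether (Williamson-type acetal formation); the MOM ether should withstand fluoride, organometallic reagents, hydride and hydrogenation and is removed by acid at the end.

**Step 2**
Reactants: 2 4-(methoxymethoxy)benzaldehyde
Product: 4 (1R)-1-[4-(methoxymethoxy)phenyl]but-3-en-1-ol, via tributylstannyl ether 3 (not isolated)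
Conditions: allylSnBu3, (R)-BINOL (20 mol %), Ti(OiPr)4 (10 mol %), 4 Å MS, CH2Cl2, −20 °C; aq. NaHCO3
Reagents that add atoms: allyltributylstannane, C=CC[Sn](CCCC)(CCCC)CCCC
Why: Keck asymmetric allylation: the BINOL–titanium Lewis acid activates the aldehyde and the allylstannane adds to one enantioface, the (R)-BINOL antipode being the one expected from the established sense for aryl aldehydes to give the (R)-carbinol that becomes C2; stannyl ether 3 is hydrolysed on work-up. The configuration should be confirmed (Mosher esters) before the material is carried on.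

**Step 3**
Reactants: 2 4-(methoxymethoxy)benzaldehyde
Product: 5 (2E)-N-methoxy-3-[4-(methoxymethoxy)phenyl]-N-methylprop-2-enamide
Conditions: (EtO)2P(O)CH2C(O)N(OMe)Me, NaH, THF, 0 °C → rt
Reagents that add atoms: diethyl {2-[methoxy(methyl)amino]-2-oxoethyl}phosphonate, CCOP(=O)(CC(=O)N(C)OC)OCC
Why: Horner–Wadsworth–Emmons olefination; the stabilised amide phosphonate should give the (E)-alkene, and the product serves twice (steps 4 and 16).

**Step 4**
Reactants: 5 (2E)-N-methoxy-3-[4-(methoxymethoxy)phenyl]-N-methylprop-2-enamide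
Product: 7 (1E)-1-[4-(methoxymethoxy)phenyl]penta-1,4-dien-3-one, via magnesium hemiaminal 6 (not isolated)
Conditions: CH2=CHMgBr, THF, −78 → 0 °C; poured into cold 1 M HCl
Reagents that add atoms: vinylmagnesium bromide, C=C[Mg]Br
Why: Weinreb ketone synthesis: the chelated adduct 6 holds until the quench, so one vinyl group is delivered; the inverse acidic quench keeps the released N,O-dimethylhydroxylamine protonated and away from the vinyl ketone, which is used without storage.

**Step 5**
Reactants: 4 (1R)-1-[4-(methoxymethoxy)phenyl]but-3-en-1-ol; 7 (1E)-1-[4-(methoxymethoxy)phenyl]penta-1,4-dien-3-one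
Product: 8 (1E,4E,7R)-7-hydroxy-1,7-bis[4-(methoxymethoxy)phenyl]hepta-1,4-dien-3-one
Conditions: second-generation Hoveyda–Grubbs catalyst RuCl2(H2IMes)(=CH-C6H4-2-OiPr) (5 mol %), 7 in excess, CH2Cl2, 40 °C
Reagents that add atoms: none
Why: Olefin cross-metathesis between a terminal homoallylic alcohol and a vinyl ketone, the standard pairing for (E)-enones since the vinyl ketone is slow to homodimerise; the conjugated, aryl-substituted alkene of 7 is far less reactive and should be left alone. The carbinol centre is not involved.

**Step 6**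
Reactants: 9 2-hydroxy-4-methoxybenzaldehyde
Product: 10 2-(benzyloxy)-4-methoxybenzaldehyde
Conditions: BnBr, K2CO3, DMF, rt
Reagents that add atoms: benzyl bromide, BrCc1ccccc1
Why: Williamson etherification of the phenoxide; benzyl is chosen for the future O5 because the hydrogenation of step 13 removes it in the operation that saturates the chain alkene.

**Step 7**
Reactants: 10 2-(benzyloxy)-4-methoxybenzaldehyde
Product: 12 2-(benzyloxy)-4-methoxyphenol, via aryl formate 11 (not isolated)
Conditions: mCPBA, CH2Cl2, 0 °C → rt; then KOH, MeOH–H2O, rt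
Reagents that add atoms: 3-chloroperbenzoic acid, OOC(=O)c1cccc(Cl)c1
Why: Baeyer–Villiger (Dakin-type) oxidation: in the peracid adduct the electron-rich aryl group migrates in preference to hydride to give formate 11, which is saponified; the formyl carbon is thereby replaced by the oxygen that will carry the triflate.

**Step 8**
Reactants: 12 2-(benzyloxy)-4-methoxyphenol
Product: 13 2-(benzyloxy)-4-methoxyphenyl N-(propan-2-yl)carbamate
Conditions: i-PrNCO, Et3N (cat.), CH2Cl2, rt
Reagents that add atoms: isopropyl isocyanate, CC(C)N=C=O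
Why: Base-catalysed addition of the phenol to the isocyanate; the carbamate is the directing group for step 9 and can later be removed under mild base.

**Step 9**
Reactants: 13 2-(benzyloxy)-4-methoxyphenyl N-(propan-2-yl)carbamate
Product: 17 2-(benzyloxy)-4-methoxy-6-(trimethylsilyl)phenyl N-(propan-2-yl)carbamate, via N-silyl carbamate 14 (not isolated), via aryllithium 15 (not isolated), via N-silyl C-silyl carbamate 16 (not isolated)
Conditions: TBSOTf, TMEDA, Et2O, 0 °C → rt; n-BuLi, TMEDA, −78 °C; TMSCl, −78 °C → rt; aq. NaHSO4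
Reagents that add atoms: chlorotrimethylsilane, C[Si](C)(C)Cl
Why: Directed ortho-metalation: N-silylation in the flask (14) masks the N–H, the carbamate carbonyl directs butyllithium to its only free ortho position, C6 (15), and the chlorosilane traps the aryllithium (16); the N-silyl group is lost in the acidic work-up. The carbamate outranks the ether oxygens as a director, which should keep metalation away from C3 and from the benzylic CH2.

**Step 10**
Reactants: 17 2-(benzyloxy)-4-methoxy-6-(trimethylsilyl)phenyl N-(propan-2-yl)carbamate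
Product: 19 2-(benzyloxy)-4-methoxy-6-(trimethylsilyl)phenyl trifluoromethanesulfonate, via silyl phenol 18 (not isolated)
Conditions: Et2NH, DBU, MeCN, 40 °C; then PhNTf2, rt
Reagents that add atoms: N-phenylbis(trifluoromethanesulfonimide), O=S(=O)(N(c1ccccc1)S(=O)(=O)C(F)(F)F)C(F)(F)F
Why: The N-monosubstituted carbamate fragments under base (E1cB) to the phenoxide of 18 and isopropyl isocyanate, which diethylamine scavenges as a urea; the phenoxide is triflated in the same flask (aryl triflate formation with a triflimide).

**Step 11**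
Reactants: 8 (1E,4E,7R)-7-hydroxy-1,7-bis[4-(methoxymethoxy)phenyl]hepta-1,4-dien-3-one; 19 2-(benzyloxy)-4-methoxy-6-(trimethylsilyl)phenyl trifluoromethanesulfonate
Product: 24 (3E)-1-[(2R,4R)-5-(benzyloxy)-7-methoxy-2-[4-(methoxymethoxy)phenyl]-3,4-dihydro-2H-chromen-4-yl]-4-[4-(methoxymethoxy)phenyl]but-3-en-2-one, via cesium alkoxide 20 (not isolated), via aryne 21 (not isolated), via O-arylated aryl cesium 22 (not isolated), via cesium enolate 23 (not isolated)
Conditions: CsF (4 equiv), 18-crown-6, THF, 0 °C → rt, 19 (1.5 equiv) added slowly; aq. NH4Cl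
Reagents that add atoms: none
Why: Proposed new method: fluoride removes the trimethylsilyl group of 19 and triflate leaves to give aryne 21, while fluoride as base converts 8 into alkoxide 20; the alkoxide should add to the aryne carbon remote from the benzyloxy group (the future C8a), the more electrophilic terminus of a 3-alkoxy aryne, so that the carbanion of 22 sits on C4a next to the inductively withdrawing oxygen. The carbanion of 22 then adds to the β-carbon of the nearer enone in a 6-exo-trig Michael closure that forms C4–C4a and the pyran ring, and the cross-conjugated enolate 23 is protonated at carbon. The closest known reaction type is the insertion of arynes into ortho-hydroxychalcones, where a phenoxide adds to the aryne and the aryl anion closes onto the enone to give 9-substituted xanthenes; O-arylation of aliphatic alcohols by arynes is also known, but an aliphatic alkoxide combined with a chroman-forming closure has not been shown. C2 keeps the (R) configuration of step 2 because its C–O bond is never broken. The new centre C4 is under substrate control: in a half-chair transition state the C2 aryl group should be equatorial and the enone arm pseudoaxial, because a pseudoequatorial arm would be pressed against the C5 benzyloxy group, and this gives the 2,4-trans isomer, (4R) in 24. The step needs three selectivities: distal addition to the aryne (secured by the C5 benzyloxy group and by the unhindered position next to C8a), attack on the near and not the far enone (only the near one gives a six-membered ring), and ring closure ahead of protonation of 22 (favoured by the aprotic medium and the intramolecular activated acceptor). The far enone remains for the reduction of step 12.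

**Step 12**
Reactants: 24 (3E)-1-[(2R,4R)-5-(benzyloxy)-7-methoxy-2-[4-(methoxymethoxy)phenyl]-3,4-dihydro-2H-chromen-4-yl]-4-[4-(methoxymethoxy)phenyl]but-3-en-2-one
Product: 26 (2S,3E)-1-[(2R,4S)-5-(benzyloxy)-7-methoxy-2-[4-(methoxymethoxy)phenyl]-3,4-dihydro-2H-chromen-4-yl]-4-[4-(methoxymethoxy)phenyl]but-3-en-2-ol, via catechol borate 25 (not isolated)
Conditions: (R)-2-methyl-CBS-oxazaborolidine (20 mol %), catecholborane, toluene, −78 °C; MeOH, then 1 M NaOH wash
Reagents that add atoms: none
Why: Corey–Bakshi–Shibata reduction: the ketone binds the oxazaborolidine–borane complex with the styryl group as the large substituent and hydride is delivered to one face, which with the (R)-catalyst should give the (S)-allylic alcohol, the arrangement that is (2''R) in the target once the alkene is saturated. Catecholborane at low temperature avoids hydroboration and 1,4-reduction; borate 25 is hydrolysed on work-up.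

**Step 13**
Reactants: 26 (2S,3E)-1-[(2R,4S)-5-(benzyloxy)-7-methoxy-2-[4-(methoxymethoxy)phenyl]-3,4-dihydro-2H-chromen-4-yl]-4-[4-(methoxymethoxy)phenyl]but-3-en-2-ol
Product: 27 (2R,4S)-4-{(2R)-2-hydroxy-4-[4-(methoxymethoxy)phenyl]butyl}-7-methoxy-2-[4-(methoxymethoxy)phenyl]-3,4-dihydro-2H-chromen-5-ol
Conditions: H2 (1 atm), 10% Pd/C, EtOAc, rt
Reagents that add atoms: none
Why: Heterogeneous catalytic hydrogenation saturates the styrenyl alkene and hydrogenolyses the benzyl ether in one operation; the MOM ethers and the C2–O1 bond of the flavan are expected to survive at one atmosphere in a neutral solvent. C2'' is untouched; its label becomes R only because the vinyl group turns into an alkyl group.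

**Step 14**
Reactants: 27 (2R,4S)-4-{(2R)-2-hydroxy-4-[4-(methoxymethoxy)phenyl]butyl}-7-methoxy-2-[4-(methoxymethoxy)phenyl]-3,4-dihydro-2H-chromen-5-ol
Product: 28 (2R,4R)-5-[(tert-butyldimethylsilyl)oxy]-4-{(2R)-2-[(tert-butyldimethylsilyl)oxy]-4-[4-(methoxymethoxy)phenyl]butyl}-7-methoxy-2-[4-(methoxymethoxy)phenyl]-3,4-dihydro-2H-chromene
Conditions: TBSCl, imidazole, DMF, rt → 40 °C
Reagents that add atoms: tert-butyldimethylsilyl chloride, CC(C)(C)[Si](C)(C)Cl
Why: Silylation of the phenol and the secondary alcohol with the silyl chloride and imidazole; the chloride is used and not a silyl triflate because silyl triflates exchange aryl MOM ethers.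

**Step 15**
Reactants: 28 (2R,4R)-5-[(tert-butyldimethylsilyl)oxy]-4-{(2R)-2-[(tert-butyldimethylsilyl)oxy]-4-[4-(methoxymethoxy)phenyl]butyl}-7-methoxy-2-[4-(methoxymethoxy)phenyl]-3,4-dihydro-2H-chromene
Product: 29 (2R,4R)-8-bromo-5-[(tert-butyldimethylsilyl)oxy]-4-{(2R)-2-[(tert-butyldimethylsilyl)oxy]-4-[4-(methoxymethoxy)phenyl]butyl}-7-methoxy-2-[4-(methoxymethoxy)phenyl]-3,4-dihydro-2H-chromene
Conditions: NBS (1.0 equiv), CH2Cl2, −78 → −20 °C, dark
Reagents that add atoms: N-bromosuccinimide, O=C1CCC(=O)N1Br
Why: Electrophilic aromatic bromination of the phloroglucinol-type ring A, which is far more reactive than the two mono-oxygenated aryl rings. Of its two free positions, C6 is flanked by the bulky silyloxy group, which the C4 chain forces to lean towards C6, whereas C8 lies next to the ring oxygen tied back in the pyran, so bromine should enter at C8.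

**Step 16**
Reactants: 29 (2R,4R)-8-bromo-5-[(tert-butyldimethylsilyl)oxy]-4-{(2R)-2-[(tert-butyldimethylsilyl)oxy]-4-[4-(methoxymethoxy)phenyl]butyl}-7-methoxy-2-[4-(methoxymethoxy)phenyl]-3,4-dihydro-2H-chromene; 5 (2E)-N-methoxy-3-[4-(methoxymethoxy)phenyl]-N-methylprop-2-enamide
Product: 32 (2E)-1-[(2R,4R)-5-[(tert-butyldimethylsilyl)oxy]-4-{(2R)-2-[(tert-butyldimethylsilyl)oxy]-4-[4-(methoxymethoxy)phenyl]butyl}-7-methoxy-2-[4-(methoxymethoxy)phenyl]-3,4-dihydro-2H-chromen-8-yl]-3-[4-(methoxymethoxy)phenyl]prop-2-en-1-one, via aryllithium 30 (not isolated), via lithium hemiaminal 31 (not isolated)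
Conditions: t-BuLi (2.1 equiv), THF, −78 °C; then 5, −78 → −20 °C; aq. NH4Cl
Reagents that add atoms: none
Why: Bromine–lithium exchange at −78 °C is much faster than deprotonation next to the MOM ethers, so aryllithium 30 forms only at C8; it adds to the carbonyl of the N-methoxy-N-methylamide to give the chelated adduct 31, which holds until the quench and then releases the enone (Weinreb ketone synthesis), so the chalcone arrives with its (E)-alkene intact.

**Step 17**
Reactants: 32 (2E)-1-[(2R,4R)-5-[(tert-butyldimethylsilyl)oxy]-4-{(2R)-2-[(tert-butyldimethylsilyl)oxy]-4-[4-(methoxymethoxy)phenyl]butyl}-7-methoxy-2-[4-(methoxymethoxy)phenyl]-3,4-dihydro-2H-chromen-8-yl]-3-[4-(methoxymethoxy)phenyl]prop-2-en-1-one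
Product: 33 (2E)-1-[(2R,4S)-5-hydroxy-4-[(2R)-2-hydroxy-4-(4-hydroxyphenyl)butyl]-2-(4-hydroxyphenyl)-7-methoxy-3,4-dihydro-2H-chromen-8-yl]-3-(4-hydroxyphenyl)prop-2-en-1-one
Conditions: 3 M aq. HCl, MeOH–THF, rt → 40 °C
Reagents that add atoms: none
Why: Acid-catalysed methanolysis cleaves the three MOM acetals and both silyl ethers in one operation (acetal and silyl ether solvolysis); the conditions are kept mild because the C2–O1 bond is benzylic to a para-oxygenated ring.

## Compound list

1 | 4-hydroxybenzaldehyde | O=Cc1ccc(O)cc1 | starting material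
2 | 4-(methoxymethoxy)benzaldehyde | COCOc1ccc(C=O)cc1 | intermediate
3 | tributyl{(1R)-1-[4-(methoxymethoxy)phenyl]but-3-en-1-yloxy}stannane, stannyl ether of 4, not isolated | CCCC[Sn](CCCC)(CCCC)O[C@@H](c1ccc(OCOC)cc1)CC=C | intermediate
4 | (1R)-1-[4-(methoxymethoxy)phenyl]but-3-en-1-ol | O[C@@H](c1ccc(OCOC)cc1)CC=C | intermediate
5 | (2E)-N-methoxy-3-[4-(methoxymethoxy)phenyl]-N-methylprop-2-enamide | CON(C)C(=O)/C=C/c1ccc(OCOC)cc1 | intermediate
6 | bromomagnesium (4E)-3-[methoxy(methyl)amino]-5-[4-(methoxymethoxy)phenyl]penta-1,4-dien-3-olate, not isolated | C=CC(O[Mg]Br)(N(C)OC)/C=C/c1ccc(OCOC)cc1 | intermediate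
7 | (1E)-1-[4-(methoxymethoxy)phenyl]penta-1,4-dien-3-one | C=CC(=O)/C=C/c1ccc(OCOC)cc1 | intermediate
8 | (1E,4E,7R)-7-hydroxy-1,7-bis[4-(methoxymethoxy)phenyl]hepta-1,4-dien-3-one | O[C@@H](c1ccc(OCOC)cc1)C/C=C/C(=O)/C=C/c1ccc(OCOC)cc1 | intermediate
9 | 2-hydroxy-4-methoxybenzaldehyde | COc1ccc(C=O)c(O)c1 | starting material
10 | 2-(benzyloxy)-4-methoxybenzaldehyde | COc1ccc(C=O)c(OCc2ccccc2)c1 | intermediate
11 | 2-(benzyloxy)-4-methoxyphenyl formate, not isolated | COc1ccc(OC=O)c(OCc2ccccc2)c1 | intermediate
12 | 2-(benzyloxy)-4-methoxyphenol | COc1ccc(O)c(OCc2ccccc2)c1 | intermediate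
13 | 2-(benzyloxy)-4-methoxyphenyl N-(propan-2-yl)carbamate | COc1ccc(OC(=O)NC(C)C)c(OCc2ccccc2)c1 | intermediate
14 | 2-(benzyloxy)-4-methoxyphenyl N-(tert-butyldimethylsilyl)-N-(propan-2-yl)carbamate, not isolated | COc1ccc(OC(=O)N(C(C)C)[Si](C)(C)C(C)(C)C)c(OCc2ccccc2)c1 | intermediate
15 | 6-lithio derivative of 14 (lithium ortho to the carbamate oxygen, remote from the benzyloxy group), not isolated | COc1cc([Li])c(OC(=O)N(C(C)C)[Si](C)(C)C(C)(C)C)c(OCc2ccccc2)c1 | intermediate
16 | 2-(benzyloxy)-4-methoxy-6-(trimethylsilyl)phenyl N-(tert-butyldimethylsilyl)-N-(propan-2-yl)carbamate, not isolated | COc1cc([Si](C)(C)C)c(OC(=O)N(C(C)C)[Si](C)(C)C(C)(C)C)c(OCc2ccccc2)c1 | intermediate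
17 | 2-(benzyloxy)-4-methoxy-6-(trimethylsilyl)phenyl N-(propan-2-yl)carbamate | COc1cc([Si](C)(C)C)c(OC(=O)NC(C)C)c(OCc2ccccc2)c1 | intermediate
18 | 2-(benzyloxy)-4-methoxy-6-(trimethylsilyl)phenol, formed as its amidinium phenoxide, not isolated | COc1cc([Si](C)(C)C)c(O)c(OCc2ccccc2)c1 | intermediate
19 | 2-(benzyloxy)-4-methoxy-6-(trimethylsilyl)phenyl trifluoromethanesulfonate | COc1cc(OCc2ccccc2)c(OS(=O)(=O)C(F)(F)F)c([Si](C)(C)C)c1 | intermediate
20 | cesium alkoxide of 8, not isolated | [Cs]O[C@@H](c1ccc(OCOC)cc1)C/C=C/C(=O)/C=C/c1ccc(OCOC)cc1 | intermediate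
21 | 3-(benzyloxy)-5-methoxybenzyne (aryne bond between the former triflate and silyl carbons of 19), not isolated | COC1=CC#CC(OCc2ccccc2)=C1 | intermediate
22 | aryl cesium in which the oxygen of 8 is bound to the aryne carbon remote from the benzyloxy group and the carbanion sits on the carbon between the two oxygens, (R) at the carbinol carbon, not isolated | [Cs]c1c(OCc2ccccc2)cc(OC)cc1O[C@@H](c1ccc(OCOC)cc1)C/C=C/C(=O)/C=C/c1ccc(OCOC)cc1 | intermediate
23 | cesium enolate of 24 (enolate alkene between C1'' and C2''), not isolated | COc1cc(OCc3ccccc3)c2c(c1)O[C@@H](c1ccc(OCOC)cc1)C[C@@H]2C=C(O[Cs])/C=C/c1ccc(OCOC)cc1 | intermediate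
24 | (3E)-1-[(2R,4R)-5-(benzyloxy)-7-methoxy-2-[4-(methoxymethoxy)phenyl]-3,4-dihydro-2H-chromen-4-yl]-4-[4-(methoxymethoxy)phenyl]but-3-en-2-one (2,4-trans) | COc1cc(OCc3ccccc3)c2c(c1)O[C@@H](c1ccc(OCOC)cc1)C[C@@H]2CC(=O)/C=C/c1ccc(OCOC)cc1 | intermediate
25 | 1,3,2-benzodioxaborol-2-yl (catechol borate) ester of 26, not isolated | COc1cc(OCc3ccccc3)c2c(c1)O[C@@H](c1ccc(OCOC)cc1)C[C@@H]2C[C@H](OB1Oc2ccccc2O1)/C=C/c1ccc(OCOC)cc1 | intermediate
26 | (2S,3E)-1-[(2R,4S)-5-(benzyloxy)-7-methoxy-2-[4-(methoxymethoxy)phenyl]-3,4-dihydro-2H-chromen-4-yl]-4-[4-(methoxymethoxy)phenyl]but-3-en-2-ol | COc1cc(OCc3ccccc3)c2c(c1)O[C@@H](c1ccc(OCOC)cc1)C[C@@H]2C[C@H](O)/C=C/c1ccc(OCOC)cc1 | intermediate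
27 | (2R,4S)-4-{(2R)-2-hydroxy-4-[4-(methoxymethoxy)phenyl]butyl}-7-methoxy-2-[4-(methoxymethoxy)phenyl]-3,4-dihydro-2H-chromen-5-ol | COc1cc(O)c2c(c1)O[C@@H](c1ccc(OCOC)cc1)C[C@@H]2C[C@H](O)CCc1ccc(OCOC)cc1 | intermediate
28 | (2R,4R)-5-[(tert-butyldimethylsilyl)oxy]-4-{(2R)-2-[(tert-butyldimethylsilyl)oxy]-4-[4-(methoxymethoxy)phenyl]butyl}-7-methoxy-2-[4-(methoxymethoxy)phenyl]-3,4-dihydro-2H-chromene | COc1cc(O[Si](C)(C)C(C)(C)C)c2c(c1)O[C@@H](c1ccc(OCOC)cc1)C[C@@H]2C[C@H](O[Si](C)(C)C(C)(C)C)CCc1ccc(OCOC)cc1 | intermediate
29 | 8-bromo derivative of 28, (2R,4R) with (2R) in the chain | COc1cc(O[Si](C)(C)C(C)(C)C)c2c(c1Br)O[C@@H](c1ccc(OCOC)cc1)C[C@@H]2C[C@H](O[Si](C)(C)C(C)(C)C)CCc1ccc(OCOC)cc1 | intermediate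
30 | 8-lithio derivative of 28, not isolated | COc1cc(O[Si](C)(C)C(C)(C)C)c2c(c1[Li])O[C@@H](c1ccc(OCOC)cc1)C[C@@H]2C[C@H](O[Si](C)(C)C(C)(C)C)CCc1ccc(OCOC)cc1 | intermediate
31 | lithium hemiaminal from 30 and 5 (C8–C(OLi)(N(OMe)Me)–CH=CH–aryl), not isolated | COc1cc(O[Si](C)(C)C(C)(C)C)c2c(c1C(O[Li])(N(C)OC)/C=C/c1ccc(OCOC)cc1)O[C@@H](c1ccc(OCOC)cc1)C[C@@H]2C[C@H](O[Si](C)(C)C(C)(C)C)CCc1ccc(OCOC)cc1 | intermediate
32 | (2E)-1-[(2R,4R)-5-[(tert-butyldimethylsilyl)oxy]-4-{(2R)-2-[(tert-butyldimethylsilyl)oxy]-4-[4-(methoxymethoxy)phenyl]butyl}-7-methoxy-2-[4-(methoxymethoxy)phenyl]-3,4-dihydro-2H-chromen-8-yl]-3-[4-(methoxymethoxy)phenyl]prop-2-en-1-one | COc1cc(O[Si](C)(C)C(C)(C)C)c2c(c1C(=O)/C=C/c1ccc(OCOC)cc1)O[C@@H](c1ccc(OCOC)cc1)C[C@@H]2C[C@H](O[Si](C)(C)C(C)(C)C)CCc1ccc(OCOC)cc1 | intermediate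
33 | (2E)-1-[(2R,4S)-5-hydroxy-4-[(2R)-2-hydroxy-4-(4-hydroxyphenyl)butyl]-2-(4-hydroxyphenyl)-7-methoxy-3,4-dihydro-2H-chromen-8-yl]-3-(4-hydroxyphenyl)prop-2-en-1-one | COc1cc(O)c2c(c1C(=O)/C=C/c1ccc(O)cc1)O[C@@H](c1ccc(O)cc1)C[C@@H]2C[C@H](O)CCc1ccc(O)cc1 | target

## Step count and least certain steps

Total: 17 steps. Longest linear sequence: 12 steps (9 → 10 → 12 → 13 → 17 → 19 → 24 → 26 → 27 → 28 → 29 → 32 → 33; steps 6–17).

**Step 11 (key step, new method).**
- Most likely failure: protonation of the aryl anion of 22 before it closes, which would stop at the open aryl ether. Alkoxide 20 may also fragment by a retro-vinylogous aldol or dehydrate under base, since it is a δ-oxy enone. Facial selectivity at C4 may be poor, because the trans preference rests only on the peri interaction with the C5 benzyloxy group.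
- Fallback (known chemistry), from 19 and 4, returning at 24. The two bonds are made one at a time.
  - Iododesilylation of 19 (ICl, CH2Cl2, −78 → 0 °C) gives 2-(benzyloxy)-6-iodo-4-methoxyphenyl trifluoromethanesulfonate F1.
  - Copper-catalysed O-arylation of 4 with the iodide of F1 (CuI, 3,4,7,8-tetramethyl-1,10-phenanthroline, Cs2CO3, toluene, 90 °C) proceeds with retention, since the carbinol C–O bond is not broken, and gives 2-(benzyloxy)-4-methoxy-6-{(1R)-1-[4-(methoxymethoxy)phenyl]but-3-en-1-yloxy}phenyl trifluoromethanesulfonate F2.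
  - Cross-metathesis of F2 with 7 as in step 5 gives 2-(benzyloxy)-4-methoxy-6-{(1R,3E,6E)-1,7-bis[4-(methoxymethoxy)phenyl]-5-oxohepta-3,6-dien-1-yloxy}phenyl trifluoromethanesulfonate F3.
  - An intramolecular reductive Heck reaction of the aryl triflate (Pd(OAc)2, PPh3, HCO2Na, DMF, 80 °C; 6-exo carbopalladation of the near enone, then formate reduction of the palladium enolate) closes C4–C4a and gives 24; any cis isomer would be separated.

**Step 9.**
- Most likely failure: deprotonation at the benzylic CH2 of the benzyl ether (with Wittig rearrangement) or at C3 between the two ether oxygens instead of at C6; anionic Fries migration of the carbamate if the aryllithium warms before it is trapped.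
- Fallback, from 12, returning at 19 and bypassing steps 8–10. Amine-mediated ortho-bromination of the phenol (Br2, t-BuNH2, toluene, −78 °C) gives 2-(benzyloxy)-6-bromo-4-methoxyphenol F4. O-Silylation with hexamethyldisilazane gives [2-(benzyloxy)-6-bromo-4-methoxyphenoxy]trimethylsilane F5. Bromine–lithium exchange (n-BuLi, THF, −78 °C) triggers the 1,3 oxygen-to-carbon silyl shift (retro-Brook) to the lithium phenoxide of 18, which is triflated in the flask (Tf2O) to 19.

**Step 12.**
- Most likely failure: poor facial selectivity, because the CH2 flank carries a bulky chromanyl branch and may compete with the styryl group for the large-substituent position in the catalyst complex.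
- Fallback, from 24, returning at 26. Luche reduction (NaBH4, CeCl3·7H2O, MeOH, −40 °C) gives 26 together with its C2'' epimer, (2R,3E)-1-[(2R,4S)-5-(benzyloxy)-7-methoxy-2-[4-(methoxymethoxy)phenyl]-3,4-dihydro-2H-chromen-4-yl]-4-[4-(methoxymethoxy)phenyl]but-3-en-2-ol F6. The two are diastereomers and would be separated by chromatography; F6 is reoxidised with MnO2 to 24 and recycled.

**Step 13.**
- Most likely failure: hydrogenolysis of the allylic C–O bond before the alkene is saturated, or slow cleavage of the hindered C5 benzyl ether that invites forcing conditions and then loss of the benzylic C2–O1 bond.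
- Fallback, from 26, returning at 28. The allylic alcohol is silylated first (TBSCl, imidazole, DMF) to (2R,4R)-5-(benzyloxy)-4-{(2S,3E)-2-[(tert-butyldimethylsilyl)oxy]-4-[4-(methoxymethoxy)phenyl]but-3-en-1-yl}-7-methoxy-2-[4-(methoxymethoxy)phenyl]-3,4-dihydro-2H-chromene F7, whose silyl ether is a much poorer leaving group. Hydrogenation (H2, 10% Pd/C, EtOAc) then gives (2R,4R)-4-{(2R)-2-[(tert-butyldimethylsilyl)oxy]-4-[4-(methoxymethoxy)phenyl]butyl}-7-methoxy-2-[4-(methoxymethoxy)phenyl]-3,4-dihydro-2H-chromen-5-ol F8, and silylation of the phenol gives 28.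

**Step 15.**
- Most likely failure: bromination at C6 or at both positions, since C6 and C8 are electronically alike and the selection is steric only.
- Fallback, from 27, returning at 29. The free phenol 27 is brominated before silylation with a para-selective tribromide (Bu4NBr3, CH2Cl2–MeOH, −20 °C); C8 is para to the C5 hydroxyl, so the control changes from steric to electronic. This gives (2R,4S)-8-bromo-4-{(2R)-2-hydroxy-4-[4-(methoxymethoxy)phenyl]butyl}-7-methoxy-2-[4-(methoxymethoxy)phenyl]-3,4-dihydro-2H-chromen-5-ol F9, which is bis-silylated (TBSCl, imidazole, DMF) to 29.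

**Step 17.**
- Most likely failure: acid ionisation of the C2–O1 bond, with epimerisation at C2 or ring opening through a para-oxygenated benzylic cation; addition of methanol to the chalcone.
- Fallback, from 32, returning at 33, in two stages without protic acid. HF·pyridine (THF–pyridine, 0 °C) removes both silyl ethers to give (2E)-1-[(2R,4S)-5-hydroxy-4-{(2R)-2-hydroxy-4-[4-(methoxymethoxy)phenyl]butyl}-7-methoxy-2-[4-(methoxymethoxy)phenyl]-3,4-dihydro-2H-chromen-8-yl]-3-[4-(methoxymethoxy)phenyl]prop-2-en-1-one F10. The aryl MOM ethers are then cleaved with trimethylsilyl triflate and 2,2'-bipyridyl (CH2Cl2, 0 °C) followed by water, giving 33.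

## Further compounds

F1 | step 11 | 2-(benzyloxy)-6-iodo-4-methoxyphenyl trifluoromethanesulfonate | COc1cc(OCc2ccccc2)c(OS(=O)(=O)C(F)(F)F)c(I)c1
F2 | step 11 | 2-(benzyloxy)-4-methoxy-6-{(1R)-1-[4-(methoxymethoxy)phenyl]but-3-en-1-yloxy}phenyl trifluoromethanesulfonate | COc1cc(OCc2ccccc2)c(OS(=O)(=O)C(F)(F)F)c(c1)O[C@@H](c1ccc(OCOC)cc1)CC=C
F3 | step 11 | 2-(benzyloxy)-4-methoxy-6-{(1R,3E,6E)-1,7-bis[4-(methoxymethoxy)phenyl]-5-oxohepta-3,6-dien-1-yloxy}phenyl trifluoromethanesulfonate | COc1cc(OCc2ccccc2)c(OS(=O)(=O)C(F)(F)F)c(c1)O[C@@H](c1ccc(OCOC)cc1)C/C=C/C(=O)/C=C/c1ccc(OCOC)cc1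
F4 | step 9 | 2-(benzyloxy)-6-bromo-4-methoxyphenol | COc1cc(Br)c(O)c(OCc2ccccc2)c1
F5 | step 9 | [2-(benzyloxy)-6-bromo-4-methoxyphenoxy]trimethylsilane | COc1cc(Br)c(O[Si](C)(C)C)c(OCc2ccccc2)c1
F6 | step 12 | (2R,3E)-1-[(2R,4S)-5-(benzyloxy)-7-methoxy-2-[4-(methoxymethoxy)phenyl]-3,4-dihydro-2H-chromen-4-yl]-4-[4-(methoxymethoxy)phenyl]but-3-en-2-ol | COc1cc(OCc3ccccc3)c2c(c1)O[C@@H](c1ccc(OCOC)cc1)C[C@@H]2C[C@@H](O)/C=C/c1ccc(OCOC)cc1
F7 | step 13 | (2R,4R)-5-(benzyloxy)-4-{(2S,3E)-2-[(tert-butyldimethylsilyl)oxy]-4-[4-(methoxymethoxy)phenyl]but-3-en-1-yl}-7-methoxy-2-[4-(methoxymethoxy)phenyl]-3,4-dihydro-2H-chromene | COc1cc(OCc3ccccc3)c2c(c1)O[C@@H](c1ccc(OCOC)cc1)C[C@@H]2C[C@H](O[Si](C)(C)C(C)(C)C)/C=C/c1ccc(OCOC)cc1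
F8 | step 13 | (2R,4R)-4-{(2R)-2-[(tert-butyldimethylsilyl)oxy]-4-[4-(methoxymethoxy)phenyl]butyl}-7-methoxy-2-[4-(methoxymethoxy)phenyl]-3,4-dihydro-2H-chromen-5-ol | COc1cc(O)c2c(c1)O[C@@H](c1ccc(OCOC)cc1)C[C@@H]2C[C@H](O[Si](C)(C)C(C)(C)C)CCc1ccc(OCOC)cc1
F9 | step 15 | (2R,4S)-8-bromo-4-{(2R)-2-hydroxy-4-[4-(methoxymethoxy)phenyl]butyl}-7-methoxy-2-[4-(methoxymethoxy)phenyl]-3,4-dihydro-2H-chromen-5-ol | COc1cc(O)c2c(c1Br)O[C@@H](c1ccc(OCOC)cc1)C[C@@H]2C[C@H](O)CCc1ccc(OCOC)cc1
F10 | step 17 | (2E)-1-[(2R,4S)-5-hydroxy-4-{(2R)-2-hydroxy-4-[4-(methoxymethoxy)phenyl]butyl}-7-methoxy-2-[4-(methoxymethoxy)phenyl]-3,4-dihydro-2H-chromen-8-yl]-3-[4-(methoxymethoxy)phenyl]prop-2-en-1-one | COc1cc(O)c2c(c1C(=O)/C=C/c1ccc(OCOC)cc1)O[C@@H](c1ccc(OCOC)cc1)C[C@@H]2C[C@H](O)CCc1ccc(OCOC)cc1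
A1 | alternative 1 | 2-[(2R,4S,6R)-2-{4-[(tert-butyldimethylsilyl)oxy]phenyl}-6-(2-{4-[(tert-butyldimethylsilyl)oxy]phenyl}ethyl)oxan-4-yl]benzene-1,3,5-triol (all-cis) | O1[C@@H](c2ccc(O[Si](C)(C)C(C)(C)C)cc2)C[C@@H](c2c(O)cc(O)cc2O)C[C@H]1CCc1ccc(O[Si](C)(C)C(C)(C)C)cc1
A2 | alternative 1 | {4-[(tert-butyldimethylsilyl)oxy]phenyl}{[(3R)-1-{4-[(tert-butyldimethylsilyl)oxy]phenyl}hex-5-en-3-yl]oxy}methyl acetate, epimeric at the acetal carbon | C=CC[C@H](OC(OC(C)=O)c1ccc(O[Si](C)(C)C(C)(C)C)cc1)CCc1ccc(O[Si](C)(C)C(C)(C)C)cc1
A3 | alternative 1 | phloroglucinol (benzene-1,3,5-triol) | Oc1cc(O)cc(O)c1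
A4 | alternative 2 | (2R)-1-[(2R,4S)-8-acetyl-2-[4-(benzyloxy)phenyl]-5-[(tert-butyldimethylsilyl)oxy]-7-methoxy-3,4-dihydro-2H-chromen-4-yl]-4-{4-[(2,2-dimethylpropanoyl)oxy]phenyl}butan-2-yl acetate (2,4-trans) | COc1cc(O[Si](C)(C)C(C)(C)C)c2c(c1C(C)=O)O[C@@H](c1ccc(OCc3ccccc3)cc1)C[C@@H]2C[C@H](OC(C)=O)CCc1ccc(OC(=O)C(C)(C)C)cc1
A5 | alternative 2 | (3R,5R)-5-{3-acetyl-6-[(tert-butyldimethylsilyl)oxy]-2-hydroxy-4-methoxyphenyl}-7-[4-(benzyloxy)phenyl]-1-{4-[(2,2-dimethylpropanoyl)oxy]phenyl}heptan-3-yl acetate | COc1cc(O[Si](C)(C)C(C)(C)C)c(c(O)c1C(C)=O)[C@H](CCc1ccc(OCc3ccccc3)cc1)C[C@H](OC(C)=O)CCc1ccc(OC(=O)C(C)(C)C)cc1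
A6 | alternative 3 | (2R,4R)-2-{4-[(tert-butyldimethylsilyl)oxy]phenyl}-4-[(2R)-2-[(tert-butyldimethylsilyl)oxy]-4-{4-[(tert-butyldimethylsilyl)oxy]phenyl}butyl]-7-methoxy-3,4-dihydro-2H-chromen-5-ol (2,4-trans) | COc1cc(O)c2c(c1)O[C@@H](c1ccc(O[Si](C)(C)C(C)(C)C)cc1)C[C@@H]2C[C@H](O[Si](C)(C)C(C)(C)C)CCc1ccc(O[Si](C)(C)C(C)(C)C)cc1
A7 | alternative 3 | 2-[(3R)-3-[(tert-butyldimethylsilyl)oxy]-5-{4-[(tert-butyldimethylsilyl)oxy]phenyl}-1-hydroxypentyl]-5-methoxybenzene-1,3-diol, either configuration at C1 of the chain | COc1cc(O)c(c(O)c1)C(O)C[C@H](O[Si](C)(C)C(C)(C)C)CCc1ccc(O[Si](C)(C)C(C)(C)C)cc1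
A8 | alternative 3 | 4-[(tert-butyldimethylsilyl)oxy]styrene | C=Cc1ccc(O[Si](C)(C)C(C)(C)C)cc1
A9 | alternative 3 | 3-hydroxy-5-methoxy-2-[(3R)-3-[(tert-butyldimethylsilyl)oxy]-5-{4-[(tert-butyldimethylsilyl)oxy]phenyl}pentylidene]cyclohexa-3,5-dien-1-one (ortho-quinone methide) | O=C1C=C(OC)C=C(O)C1=CC[C@H](O[Si](C)(C)C(C)(C)C)CCc1ccc(O[Si](C)(C)C(C)(C)C)cc1
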